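## Retrosynthetic overview

1. The two halves of the target match at C6, C7 and C11 but are epimeric at C10: 10R has an axial OAc and 10'S an equatorial OAc. The route therefore makes the halves one after the other. Both ketones come from C3/C3' carbinols in the last step.
2. The axial C10–OAc comes from trans-diaxial acetoxymercuration of a Δ9(10)-olefin. The left oxepane and cyclohexene are formed last, by an epoxide-opening oxa/carba cascade of diepoxy-olefin 7.
3. The C12–C12' bond comes from a nickel reductive coupling of bicyclic iodide 6 with allylic acetate 2.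
4. The right oxepane, the cyclohexane and the equatorial C10'–OAc are formed first, in one cascade of 2 that is ended by its own allylic acetate (acetoxonium relay).
5. Compound 2 comes from a regio- and enantioselective double Shi epoxidation of farnesyl acetate, and it is used twice.

Assumption: atom labels follow squalene numbering. C1–C12 is the half written first in the SMILES and C1'–C12' is the other half. β is the face of the angular C6/C6' methyl and α is the opposite face. (2E,6E)-Farnesyl acetate and the ent-Shi ketone (L-series) are bought.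

## Route

Step 1
Reactants: 1 (2E,6E)-farnesyl acetate
Product: 2 (6S,7S,10S)-6,7:10,11-diepoxyfarnesyl acetate
Conditions: ent-Shi ketone (30 mol %), Oxone, K2CO3, Bu4NHSO4, borate/EDTA buffer, MeCN–DMM–H2O, 0 °C
Reagents that add atoms: Oxone (active salt potassium peroxymonosulfate), [K+].[O-]S(=O)(=O)OO
Why: In this Shi asymmetric epoxidation the chiral dioxirane attacks the two electron-rich trisubstituted olefins through the spiro transition state, with the ent-ketone giving the all-S epoxides, while the allylic acetate deactivates the C2–C3 olefin and leaves it untouched.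

Step 2
Reactants: 2 (6S,7S,10S)-6,7:10,11-diepoxyfarnesyl acetate
Product: 5 right-half bicyclic diol monoacetate (trans-fused oxepane–cyclohexane; 10'α-OAc equatorial), via acetoxonium triflate 3 (not isolated), via TMS ether 4 (not isolated)
Conditions: TMSOTf (1.2 equiv), 2,6-di-tert-butyl-4-methylpyridine (DTBMP), CH2Cl2, −78 °C; aq NaHCO3; then aq citric acid, THF, 0 °C
Reagents that add atoms: water, O
Why: Proposed new method: silylation of the terminal epoxide starts the biomimetic relay, in which the 6',7'-epoxide oxygen opens it at tertiary C2' to give a bicyclic epoxonium, the E-C10'=C11' olefin attacks C6' from the back side through a chair, and the allylic acetate carbonyl closes anti onto C10' to give six-membered acetoxonium 3, so that C6', C7', C11' and the equatorial C10'–O bond follow stereospecifically from the (S,S)-epoxide and the E-olefin, and kinetic hydrolysis of 3 expels the primary alkoxide and leaves the tertiary acetate; the closest known reactions are the Lewis-acid tandem oxa-/carbacyclisation of 1,5-diepoxy olefins, the Lewis-acid bicyclisation of epoxyfarnesyl acetate, and orthoester/acetoxonium opening to the more hindered ester.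

Step 3
Reactants: 5 right-half bicyclic diol monoacetate
Product: 6 right-half primary iodide (C12'–I)
Conditions: I2, PPh3, imidazole, CH2Cl2, 0 °C to rt
Reagents that add atoms: iodine, II
Why: This Appel-type iodination selects the primary C12'–OH over the hindered secondary C3'–OH, touches no stereocentre, and is helped at this β-branched carbon by transient participation of the neighbouring acetate.

Step 4
Reactants: 6 right-half primary iodide; 2 (6S,7S,10S)-6,7:10,11-diepoxyfarnesyl acetate (1.5 equiv)
Product: 7 C30 diepoxy-olefin carrying the finished right-half bicycle (10E)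
Conditions: NiCl2·glyme (10 mol %), 4,4′,4″-tri-tert-butylterpyridine, Mn powder, THF–N-ethylpyrrolidinone, 40 °C
Reagents that add atoms: none
Why: In this nickel-catalysed reductive cross-electrophile coupling the C12' radical from the iodide is joined to the unsubstituted terminus of the π-allylnickel from 2, which gives the linear product with the E-olefin retained because syn/anti exchange would need a σ-bond at the tertiary terminus; no stereocentre is formed, and free OH, ester and trisubstituted epoxides are tolerated in the amide co-solvent.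

Step 5
Reactants: 7 C30 diepoxy-olefin
Product: 9 Δ9(10)-olefin diol monoacetate (all four rings closed), via bis-TMS ether 8 (not isolated)
Conditions: TMSOTf (3 equiv), DTBMP (4 equiv), CH2Cl2 (2 mM), −78 °C; aq NaHCO3; then aq citric acid, THF, 0 °C
Reagents that add atoms: none
Why: This Lewis-acid tandem oxa-/carbacyclisation of a 1,5-diepoxy olefin (epoxonium, then chair attack of the E-olefin) sets C6, C7 and C11 as in step 2, no second olefin flanks the C10 cation so the competing 5-exo closure of squalene-type chains is excluded, and E1 loss of the aligned axial H9 gives mainly the endocyclic trisubstituted olefin, as in drimenol-type terminations.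

Step 6
Reactants: 9 Δ9(10)-olefin diol monoacetate
Product: 11 diacetate diol (10β-OAc axial; 10'α-OAc equatorial), via organomercurial 10 (not isolated)
Conditions: Hg(OAc)2 (1.1 equiv), AcOH, rt; evaporate; NaBH4, aq NaOH, THF, 0 °C
Reagents that add atoms: mercury(II) acetate, CC(=O)O[Hg]OC(C)=O
Why: In this solvomercuration–demercuration the mercurinium ion forms on the open α-face and acetate opens it at tertiary C10 from the β-face, where Markovnikov and Fürst–Plattner (trans-diaxial) control agree, so the axial (10R) acetate is installed directly and the 9α-C–Hg bond is then reduced to C–H.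

Step 7
Reactants: 11 diacetate diol
Product: 12 target CNP0325605.1
Conditions: Dess–Martin periodinane (2.5 equiv), CH2Cl2, 0 °C to rt
Reagents that add atoms: none
Why: Dess–Martin oxidation converts both secondary C3/C3' carbinols into the oxepanones under near-neutral conditions that leave the two tertiary acetates and all eight stereocentres untouched.

## Compound list

1 | (2E,6E)-farnesyl acetate | CC(C)=CCC/C(C)=C/CC/C(C)=C/COC(C)=O | starting material
2 | (2E,6S,7S,10S)-6,7:10,11-diepoxy-3,7,11-trimethyldodec-2-enyl acetate | CC1(C)O[C@H]1CC[C@]2(C)O[C@H]2CC/C(C)=C/COC(C)=O | intermediate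
3 | acetoxonium triflate: 2-methyl-1,3-dioxan-2-ylium trans-fused across C10'–C11' of the right-half bicycle, 3'-OTMS | CC1=[O+]C[C@H]2[C@]3(C)CC[C@H](O[Si](C)(C)C)C(C)(C)O[C@H]3CC[C@]2(C)O1.[O-]S(=O)(=O)C(F)(F)F | intermediate
4 | 3'-O-TMS ether of 5 | OC[C@H]1[C@]2(C)CC[C@H](O[Si](C)(C)C)C(C)(C)O[C@H]2CC[C@]1(C)OC(C)=O | intermediate
5 | right-half bicycle: trans-fused 2,2,5a,7-tetramethylperhydro-1-benzoxepine with (3'S)-OH, equatorial C11'–CH2OH, equatorial 10'α-OAc and axial 10'-CH3 | OC[C@H]1[C@]2(C)CC[C@H](O)C(C)(C)O[C@H]2CC[C@]1(C)OC(C)=O | intermediate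
6 | C12' iodide of 5 | IC[C@H]1[C@]2(C)CC[C@H](O)C(C)(C)O[C@H]2CC[C@]1(C)OC(C)=O | intermediate
7 | (3S,6S,7S,10E)-2,3:6,7-diepoxy chain joined C12–C12' to the right-half bicycle | CC1(C)O[C@H]1CC[C@]2(C)O[C@H]2CC/C(C)=C/CC[C@H]3[C@]4(C)CC[C@H](O)C(C)(C)O[C@H]4CC[C@]3(C)OC(C)=O | intermediate
8 | 3,3'-bis-O-TMS ether of 9 | CC1=CC[C@@H]2OC(C)(C)[C@@H](O[Si](C)(C)C)CC[C@@]2(C)[C@@H]1CC[C@H]3[C@]4(C)CC[C@H](O[Si](C)(C)C)C(C)(C)O[C@H]4CC[C@]3(C)OC(C)=O | intermediate
9 | tetracycle with left Δ9(10)-olefin, (3S,3'S)-diol and equatorial 10'α-OAc | CC1=CC[C@@H]2OC(C)(C)[C@@H](O)CC[C@@]2(C)[C@@H]1CC[C@H]3[C@]4(C)CC[C@H](O)C(C)(C)O[C@H]4CC[C@]3(C)OC(C)=O | intermediate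
10 | 9α-(acetoxymercurio)-10β-acetate (diaxial adduct of 9) | CC(=O)O[C@]1(C)[C@@H]([Hg]OC(C)=O)C[C@@H]2OC(C)(C)[C@@H](O)CC[C@@]2(C)[C@@H]1CC[C@H]3[C@]4(C)CC[C@H](O)C(C)(C)O[C@H]4CC[C@]3(C)OC(C)=O | intermediate
11 | (3S,3'S)-diol with axial 10β-OAc and equatorial 10'α-OAc | CC(=O)O[C@]1(C)CC[C@@H]2OC(C)(C)[C@@H](O)CC[C@@]2(C)[C@@H]1CC[C@H]3[C@]4(C)CC[C@H](O)C(C)(C)O[C@H]4CC[C@]3(C)OC(C)=O | intermediate
12 | CNP0325605.1, (6S,7S,10R,11S,6'S,7'S,10'S,11'S) | CC(=O)O[C@]1(C)CC[C@@H]2OC(C)(C)C(=O)CC[C@@]2(C)[C@@H]1CC[C@H]1[C@]2(C)CCC(=O)C(C)(C)O[C@H]2CC[C@]1(C)OC(C)=O | target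

## Step count and risks

Total step count: 7. Longest linear sequence: 7 (compound 2 enters twice).

The three steps most likely to fail are steps 2, 4 and 5.

**Step 2.** The internal acetate may lose the race to proton loss, or hydrolysis may place the acetyl group on the primary oxygen.
- The fallback sets out from 2 and returns at 5.
- The same cascade is run with excess DTBMP, and the proton-loss product is taken on. This is the Δ9'(10')-olefinic primary acetate F1.
- Mukaiyama hydration (Mn(dpm)3, PhSiH3, O2) traps the C10' radical from the open α-face and gives the equatorial tertiary alcohol F2.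
- K2CO3 in MeOH frees the triol F3.
- MeC(OMe)3 with camphorsulfonic acid ties O10' and O12' together as the cyclic orthoacetate F4.
- Brief treatment with aqueous AcOH opens F4 through the same acetoxonium ion, at the primary C–O side, to give 5.

**Step 4.** The Lewis-acidic metal salts may damage the epoxides, or the olefin geometry may erode.
- The fallback sets out from 2 and 6 and returns at 7.
- Palladium-catalysed allylic sulfonylation of 2 (PhSO2Na, Pd(PPh3)4) gives the diepoxyfarnesyl phenyl sulfone F5.
- Its lithio anion (n-BuLi, THF–HMPA, −78 °C, 2.2 equiv because of the free OH) displaces the iodide of 6. This gives the C12-sulfonyl coupling product F6.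
- Palladium-catalysed hydride desulfonylation (PdCl2(dppp), LiBHEt3, −20 °C) delivers hydride to C12 with the E-olefin held in place and gives 7.

**Step 5.** Proton loss may favour the exocyclic olefin. That isomer would lead to the wrong C10 epimer in step 6.
- The fallback sets out from 7 and returns at 12, and it sets C10 by C–C bond formation instead.
- The exocyclic C10=CH2 isomer F7 from the cascade is ozonised (O3, then Me2S) to the 28-nor-10-ketone F8. Its C11 side chain is held equatorial by enolisation equilibrium.
- MeLi/CeCl3 at −78 °C adds along the equatorial α-trajectory, because the axial path is blocked by the C6 methyl. This gives the axial tertiary alcohol F9.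
- Dess–Martin oxidation gives the diketo alcohol F10.
- Forcing acetylation (AcCl, N,N-dimethylaniline, 60 °C) gives 12.
- Any endocyclic olefin 9 formed alongside F7 continues through the main route, so both isomers are used.

Further compounds
F1 | step 2 | right-half Δ9'(10')-olefin with C12'–OAc and (3'S)-OH | CC(=O)OC[C@H]1[C@]2(C)CC[C@H](O)C(C)(C)O[C@H]2CC=C1C
F2 | step 2 | right-half equatorial 10'α-tertiary alcohol with C12'–OAc | CC(=O)OC[C@H]1[C@]2(C)CC[C@H](O)C(C)(C)O[C@H]2CC[C@]1(C)O
F3 | step 2 | right-half 3',10',12'-triol | OC[C@H]1[C@]2(C)CC[C@H](O)C(C)(C)O[C@H]2CC[C@]1(C)O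
F4 | step 2 | cyclic 10',12'-orthoacetate (2-methoxy-2-methyl-1,3-dioxane, orthoester carbon as a mixture) | COC1(C)OC[C@H]2[C@]3(C)CC[C@H](O)C(C)(C)O[C@H]3CC[C@]2(C)O1
F5 | step 4 | (6S,7S,10S)-6,7:10,11-diepoxyfarnesyl phenyl sulfone | CC1(C)O[C@H]1CC[C@]2(C)O[C@H]2CC/C(C)=C/CS(=O)(=O)c3ccccc3
F6 | step 4 | 12-phenylsulfonyl derivative of 7 (C12 epimers) | CC1(C)O[C@H]1CC[C@]2(C)O[C@H]2CC/C(C)=C/C(C[C@H]3[C@]4(C)CC[C@H](O)C(C)(C)O[C@H]4CC[C@]3(C)OC(C)=O)S(=O)(=O)c5ccccc5
F7 | step 5 | exocyclic C10=CH2 isomer of 9 | C=C1CC[C@@H]2OC(C)(C)[C@@H](O)CC[C@@]2(C)[C@@H]1CC[C@H]3[C@]4(C)CC[C@H](O)C(C)(C)O[C@H]4CC[C@]3(C)OC(C)=O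
F8 | step 5 | 28-nor-10-ketone | O=C1CC[C@@H]2OC(C)(C)[C@@H](O)CC[C@@]2(C)[C@@H]1CC[C@H]3[C@]4(C)CC[C@H](O)C(C)(C)O[C@H]4CC[C@]3(C)OC(C)=O
F9 | step 5 | axial 10β-tertiary alcohol (10-deacetyl 11) | O[C@]1(C)CC[C@@H]2OC(C)(C)[C@@H](O)CC[C@@]2(C)[C@@H]1CC[C@H]3[C@]4(C)CC[C@H](O)C(C)(C)O[C@H]4CC[C@]3(C)OC(C)=O
F10 | step 5 | 10-deacetyl target (3,3'-diketone with axial 10β-OH) | O[C@]1(C)CC[C@@H]2OC(C)(C)C(=O)CC[C@@]2(C)[C@@H]1CC[C@H]3[C@]4(C)CCC(=O)C(C)(C)O[C@H]4CC[C@]3(C)OC(C)=O
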